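**Retrosynthetic overview**

1. Target 17 is a fully substituted 2-pyranone (ring atoms O1, carbonyl C2, methoxy-bearing C3 and C4, methyl-bearing C5, chain-bearing C6). The strategy rests on its C5=C6 bond, an enol-ester alkene conjugated through C3=C4 to the lactone carbonyl.
2. C5=C6 is disconnected by ring-closing metathesis (ethylene lost), which forms the only ring last. This leads to acyclic enol ester 16, whose (2Z)-dimethoxyacrylate holds an isopropenyl group (future C5) cis to the ester, next to an alk-1-en-2-yl ester (future C6).
3. The O1–C6 enol-ester bond is disconnected by Markovnikov addition of a carboxylic acid to a terminal alkyne, giving acid 10 and alkyne 15.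
4. Acid 10 comes from methyl methoxyacetate by formylation/O-methylation, then ester-directed C3 lithiation and Negishi isopropenylation, which fixes the 2Z geometry. Alkyne 15 comes from 10-bromodecan-1-ol by thiolate displacement, bromination and acetylide alkylation.

Key step: step 8

Remark: the O-methylation in step 1 is taken to give the acrylate with the 3-methoxy group anti to the ester (2Z), the usual outcome for formyl-ester enolates. Any 2E isomer is removed before step 2, since only the 2Z isomer has its C3–H cis to the ester.

**Route**

Step 1
Reactants: 1 methyl methoxyacetate; 2 methyl formate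
Product: 4 methyl (2Z)-2,3-dimethoxyprop-2-enoate, via sodium enolate 3 (not isolated)
Conditions: NaH, HCO2Me (excess), THF, 0 °C to rt; then Me2SO4, DMF, rt
Reagents that add atoms: dimethyl sulfate, COS(=O)(=O)OC
Why: Crossed Claisen condensation with the non-enolizable formate should give the formyl-ester enolate, and O-alkylation by the hard electrophile in DMF should place the new methoxy group anti to the ester, as is general for β-methoxyacrylates.

Step 2
Reactants: 4 methyl (2Z)-2,3-dimethoxyprop-2-enoate; 5 2-bromopropene
Product: 8 methyl (2Z)-2,3-dimethoxy-4-methylpenta-2,4-dienoate, via alkenyllithium 6 (not isolated), via alkenylzinc chloride 7 (not isolated)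
Conditions: LiN(iPr)2, THF, −95 °C; ZnCl2, −95 °C to 0 °C; then 5, Pd(PPh3)4 (cat.), THF, rt to 40 °C
Reagents that add atoms: none
Why: The ester carbonyl directs lithiation to the cis C3–H (chelate-stabilized alkenyllithium), and transmetalation to zinc followed by Negishi coupling proceeds with retention, so the isopropenyl group should end up cis to the ester (2Z).

Step 3
Reactants: 8 methyl (2Z)-2,3-dimethoxy-4-methylpenta-2,4-dienoate
Product: 10 (2Z)-2,3-dimethoxy-4-methylpenta-2,4-dienoic acid, via lithium carboxylate 9 (not isolated)
Conditions: LiOH, THF/H2O, 0 °C to rt; then 1 M HCl to pH 4, 0 °C, extraction, used at once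
Reagents that add atoms: lithium hydroxide, [Li+].[OH-]
Why: Ester saponification by acyl–oxygen cleavage should proceed, since the donor-substituted acrylate resists conjugate attack, and cold, mild acidification should spare the acid-sensitive 2-methoxydiene and avoid lactonization onto the isopropenyl group.

Step 4
Reactants: 11 10-bromodecan-1-ol
Product: 12 10-(methylsulfanyl)decan-1-ol
Conditions: NaSMe, MeOH, 0 °C to rt
Reagents that add atoms: sodium methanethiolate, C[S-].[Na+]
Why: SN2 displacement of the primary bromide by the soft thiolate should be far faster than any reaction of the free hydroxyl.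

Step 5
Reactants: 12 10-(methylsulfanyl)decan-1-ol
Product: 13 1-bromo-10-(methylsulfanyl)decane
Conditions: CBr4, PPh3, CH2Cl2, 0 °C
Reagents that add atoms: carbon tetrabromide, BrC(Br)(Br)Br
Why: Appel bromination of a primary alcohol under neutral conditions should leave the dialkyl sulfide untouched.

Step 6
Reactants: 13 1-bromo-10-(methylsulfanyl)decane; 14 lithium acetylide ethylenediamine complex
Product: 15 12-(methylsulfanyl)dodec-1-yne
Conditions: LiC≡CH·H2NCH2CH2NH2, DMSO, 10 °C to rt
Reagents that add atoms: none
Why: SN2 alkylation of lithium acetylide by a primary bromide in DMSO is a standard terminal-alkyne synthesis and the thioether is inert to it.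

Step 7
Reactants: 10 (2Z)-2,3-dimethoxy-4-methylpenta-2,4-dienoic acid; 15 12-(methylsulfanyl)dodec-1-yne
Product: 16 12-(methylsulfanyl)dodec-1-en-2-yl (2Z)-2,3-dimethoxy-4-methylpenta-2,4-dienoate
Conditions: RuCl2(p-cymene)(PPh3) (cat.), Na2CO3 (cat.), toluene, 60 °C
Reagents that add atoms: none
Why: Ruthenium-catalysed Markovnikov addition of a carboxylic acid to a terminal alkyne (carboxylate attack at the internal carbon of the coordinated alkyne, then protonolysis) should give the alk-1-en-2-yl ester, with the carbonate buffer suppressing acid-induced lactonization of 10.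

Step 8
Reactants: 16 12-(methylsulfanyl)dodec-1-en-2-yl (2Z)-2,3-dimethoxy-4-methylpenta-2,4-dienoate
Product: 17 3,4-dimethoxy-5-methyl-6-[10-(methylsulfanyl)decyl]-2H-pyran-2-one
Conditions: Mo(N-2,6-iPr2C6H3)(CHCMe2Ph)[OCMe(CF3)2]2 (20 mol %, two portions), benzene, 0.003 M, 60 °C, slow argon purge to remove ethylene, rigorously dry and oxygen-free
Reagents that add atoms: none
Why: Proposed new method: the molybdenum neophylidene should add by [2+2] cycloaddition to one of the two 1,1-disubstituted alkene termini of 16 (the isopropenyl group or the enol-ester methylene), cycloreversion leaving a disubstituted alkylidene on the chain that then adds across the other terminus within the molecule; cycloreversion of this second molybdacyclobutane forms the C5=C6 bond and returns Mo=CH2, so ethylene is the only by-product. The closest known reaction types are ring-closing metathesis to tetrasubstituted cycloalkenes and to cyclic enol ethers with this class of molybdenum imido alkylidene, whereas closure onto an enol-ester alkene to give a fully unsaturated 2-pyranone has not been shown. The single ring (O1, C2, C3, C4, C5, C6) closes as a six-membered ring by intramolecular alkene metathesis with C5=C6 as the new endocyclic alkene, and no stereocenter is formed. The selectivity needed is ring closure over oligomerization or stalling at the hindered alkenes: the 2Z geometry fixed in step 2 holds the isopropenyl group and the ester on the same side of C3=C4, homodimerization of 1,1-disubstituted alkenes is intrinsically slow, and high dilution with removal of ethylene should pull the system toward the conjugated pyranone. The molybdenum catalyst is chosen over ruthenium carbenes because it turns over on tetrasubstituted and heteroatom-substituted alkenes and tolerates the dialkyl sulfide.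

**Compound list**

1 | methyl methoxyacetate | COCC(=O)OC | starting material
2 | methyl formate | COC=O | starting material
3 | sodium 2,3-dimethoxy-3-oxoprop-1-en-1-olate (enolate geometry not fixed) | [Na+].[O-]C=C(OC)C(=O)OC | intermediate
4 | methyl (2Z)-2,3-dimethoxyprop-2-enoate | COC(=O)/C(OC)=C/OC | intermediate
5 | 2-bromopropene | C=C(C)Br | starting material
6 | methyl (2Z)-3-lithio-2,3-dimethoxyprop-2-enoate (lithium cis to the ester) | COC(=O)/C(OC)=C(/OC)[Li] | intermediate
7 | chloro[(1E)-1,2,3-trimethoxy-3-oxoprop-1-en-1-yl]zinc (zinc cis to the ester) | COC(=O)/C(OC)=C(/OC)[Zn]Cl | intermediate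
8 | methyl (2Z)-2,3-dimethoxy-4-methylpenta-2,4-dienoate | COC(=O)/C(OC)=C(/OC)C(C)=C | intermediate
9 | lithium (2Z)-2,3-dimethoxy-4-methylpenta-2,4-dienoate | [Li+].[O-]C(=O)/C(OC)=C(/OC)C(C)=C | intermediate
10 | (2Z)-2,3-dimethoxy-4-methylpenta-2,4-dienoic acid | OC(=O)/C(OC)=C(/OC)C(C)=C | intermediate
11 | 10-bromodecan-1-ol | OCCCCCCCCCCBr | starting material
12 | 10-(methylsulfanyl)decan-1-ol | CSCCCCCCCCCCO | intermediate
13 | 1-bromo-10-(methylsulfanyl)decane | CSCCCCCCCCCCBr | intermediate
14 | lithium acetylide ethylenediamine complex | [Li]C#C.NCCN | starting material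
15 | 12-(methylsulfanyl)dodec-1-yne | C#CCCCCCCCCCCSC | intermediate
16 | 12-(methylsulfanyl)dodec-1-en-2-yl (2Z)-2,3-dimethoxy-4-methylpenta-2,4-dienoate | C=C(CCCCCCCCCCSC)OC(=O)/C(OC)=C(/OC)C(C)=C | intermediate
17 | 3,4-dimethoxy-5-methyl-6-[10-(methylsulfanyl)decyl]-2H-pyran-2-one | COc1c(C)c(CCCCCCCCCCSC)oc(=O)c1OC | target

**Step count**

Total steps: 8. Longest linear sequence: 5 steps (steps 1, 2, 3, 7, 8, or equally 4, 5, 6, 7, 8).

**Steps most likely to fail**

Step 8 (proposed new method). The molybdenum alkylidene may fail to engage either hindered 1,1-disubstituted alkene, may be deactivated by chelation to the ester carbonyl or sulfur, or may olefinate the enol-ester carbonyl instead of closing the ring. The fallback is the classical triketide lactonization; it sets out from 13 and 1 and comes back at 17. Bromide 13 is converted to its Grignard reagent (Mg, THF) and carboxylated with CO2 to 11-(methylsulfanyl)undecanoic acid F1, which 1,1'-carbonyldiimidazole in THF should turn into 1-(1H-imidazol-1-yl)-11-(methylsulfanyl)undecan-1-one F2. In parallel, the lithium enolate of 1 (LiN(SiMe3)2, 2 equiv, THF, −78 °C) is acylated with propanoyl chloride to methyl 2-methoxy-3-oxopentanoate F3. The dianion of F3 (NaH, then n-BuLi, THF, 0 °C) should be acylated at C4 by F2 to give methyl 2-methoxy-4-methyl-15-(methylsulfanyl)-3,5-dioxopentadecanoate F4. DBU in refluxing toluene should lactonize F4 to 4-hydroxy-3-methoxy-5-methyl-6-[10-(methylsulfanyl)decyl]-2H-pyran-2-one F5. O-Methylation of the 4-hydroxyl group (Me2SO4, K2CO3, acetone) should then give 17, with any 2-methoxy-4-pyranone isomer removed by chromatography.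

Step 7. Sulfur coordination may poison the ruthenium catalyst, Markovnikov regiocontrol may be lost, or acid 10 may lactonize onto its isopropenyl group before it adds. The fallback is O-acylation of a kinetic ketone enolate; it sets out from 13 and 10 and comes back at 16. The Grignard reagent of 13 (Mg, THF) is added to N-methoxy-N-methylacetamide at 0 °C to give 12-(methylsulfanyl)dodecan-2-one F6. Acid 10 is dehydrated with DCC (0.5 equiv, CH2Cl2, 0 °C) to (2Z)-2,3-dimethoxy-4-methylpenta-2,4-dienoic anhydride F7. Kinetic deprotonation of F6 at its methyl group (KN(SiMe3)2, THF, −78 °C) and O-acylation of the terminal potassium enolate with F7 should give 16, one half of the anhydride being recovered as 10.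

Step 2. The lithiated acrylate may lose lithium methoxide by β-elimination or self-condense before transmetalation, and coupling at the hindered alkenylzinc may be sluggish. The fallback builds the dienoate by aldol, oxidation and enolate O-methylation; it sets out from 1 and comes back at 8. Aldol addition of the lithium enolate of 1 (LiN(iPr)2, THF, −78 °C) to methacrolein should give methyl 3-hydroxy-2-methoxy-4-methylpent-4-enoate F8 (racemic diastereomer mixture). Dess–Martin oxidation (CH2Cl2, 0 °C to rt) should give methyl 2-methoxy-4-methyl-3-oxopent-4-enoate F9. O-Methylation of its dissociated potassium enolate (KN(SiMe3)2, THF/DMPU, −78 °C; then MeOTf) should give 8, since the extended enolate places the new methoxy group anti to the ester; any 2E isomer is removed by chromatography.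

**Further compounds**

F1 | step 8 | 11-(methylsulfanyl)undecanoic acid | CSCCCCCCCCCCC(=O)O
F2 | step 8 | 1-(1H-imidazol-1-yl)-11-(methylsulfanyl)undecan-1-one | CSCCCCCCCCCCC(=O)n1ccnc1
F3 | step 8 | methyl 2-methoxy-3-oxopentanoate | CCC(=O)C(OC)C(=O)OC
F4 | step 8 | methyl 2-methoxy-4-methyl-15-(methylsulfanyl)-3,5-dioxopentadecanoate | COC(=O)C(OC)C(=O)C(C)C(=O)CCCCCCCCCCSC
F5 | step 8 | 4-hydroxy-3-methoxy-5-methyl-6-[10-(methylsulfanyl)decyl]-2H-pyran-2-one | COc1c(O)c(C)c(CCCCCCCCCCSC)oc1=O
F6 | step 7 | 12-(methylsulfanyl)dodecan-2-one | CC(=O)CCCCCCCCCCSC
F7 | step 7 | (2Z)-2,3-dimethoxy-4-methylpenta-2,4-dienoic anhydride | O(C(=O)/C(OC)=C(/OC)C(C)=C)C(=O)/C(OC)=C(/OC)C(C)=C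
F8 | step 2 | methyl 3-hydroxy-2-methoxy-4-methylpent-4-enoate | COC(C(=O)OC)C(O)C(C)=C
F9 | step 2 | methyl 2-methoxy-4-methyl-3-oxopent-4-enoate | COC(C(=O)OC)C(=O)C(C)=C
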